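**Strategy.** Ring numbering: C1 (CMe2), C2–C4, C5/C6 (epoxide), C7, C8, C9 (bears carboxyl C12), C10, C11 (CHOBz). C12, C9, C10 and C11 are carried as a furan (ring atoms C11, C10, C9, C12, O) bridged from C11 to C9 by the C1–C8 chain. Singlet oxygen adds across the furan α-carbons C11 and C12; amine-induced endoperoxide collapse through the lone α-hydrogen (C12–H) creates the C12 lactone carbonyl and the C11 hemiketal at once, giving the bridged γ-hydroxybutenolide, a masked C11-keto C12-acid. The precursor is an achiral [8](2,4)furanophane with E C5=C6, closed by B-alkyl Suzuki coupling.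

Key step: step 7

Remark: hydroxybutenolide 17 has a single stereocentre (C11) and should form as a racemate, not as epimers; this centre is erased in step 8.
Assumption: in the CBS reduction the tert-alkyl C1 flank of the C11 ketone is taken as the large group; the catalyst enantiomer in step 10 follows from this model.

**Step 1**
Reactants: 1 methyl 4-bromofuran-2-carboxylate; 2 methylmagnesium bromide
Product: 4 2-(4-bromofuran-2-yl)propan-2-ol, via methyl ketone 3 (not isolated)
Conditions: MeMgBr (2.5 equiv), THF, 0 °C → rt; aq. NH4Cl
Reagents that add atoms: none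
Why: Double Grignard addition to the ester through the methyl ketone should give the tertiary carbinol, the furyl C–Br bond being inert to MeMgBr at this temperature.

**Step 2**
Reactants: 4 2-(4-bromofuran-2-yl)propan-2-ol; 5 allyltrimethylsilane
Product: 6 4-bromo-2-(2-methylpent-4-en-2-yl)furan
Conditions: allylTMS (3 equiv), InCl3 (10 mol%), CH2Cl2, 0 °C → rt
Reagents that add atoms: none
Why: Lewis-acid ionization should give a tertiary, furan-stabilized cation that the allylsilane traps at the exocyclic carbon (Hosomi–Sakurai-type SN1 allylation of a tertiary heteroaryl carbinol), the ring bromine lowering the nucleophilicity of the furan so that self-alkylation is held back.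

**Step 3**
Reactants: 7 pent-3-yn-1-ol
Product: 9 (E)-4-iodopent-3-en-1-ol, via alkenylzirconocene 8 (not isolated)
Conditions: Cp2Zr(H)Cl (3 equiv), THF, rt → 50 °C; then I2, 0 °C
Reagents that add atoms: iodine, II
Why: Syn hydrozirconation with Schwartz reagent (the first equivalent forming the zirconium alkoxide), equilibrated by excess reagent to the less hindered isomer with Zr on the methyl-bearing carbon, followed by iodinolysis with retention should give the iodide with I trans to the CH2 chain.

**Step 4**
Reactants: 9 (E)-4-iodopent-3-en-1-ol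
Product: 10 (E)-4-iodopent-3-en-1-yl trifluoromethanesulfonate
Conditions: Tf2O, 2,6-lutidine, CH2Cl2, −78 °C; used at once
Reagents that add atoms: triflic anhydride, O=S(=O)(OS(=O)(=O)C(F)(F)F)C(F)(F)F
Why: O-Sulfonylation of the primary alcohol at low temperature with a hindered base should give the triflate without touching the alkenyl iodide.

**Step 5**
Reactants: 6 4-bromo-2-(2-methylpent-4-en-2-yl)furan; 10 (E)-4-iodopent-3-en-1-yl trifluoromethanesulfonate
Product: 13 4-[(E)-4-iodopent-3-en-1-yl]-2-(2-methylpent-4-en-2-yl)furan, via furyllithium 11 (not isolated), via furylmagnesium bromide 12 (not isolated)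
Conditions: t-BuLi (2.0 equiv), Et2O, −78 °C; MgBr2·OEt2; then 10, CuBr·SMe2 (10 mol%), THF, −78 → −20 °C
Reagents that add atoms: none
Why: Bromine–lithium exchange at −78 °C should give the β-furyl anion regiospecifically, and after transmetalation to magnesium a copper-catalysed SN2 displacement of the primary triflate (Kochi-type coupling) forms C8–C9, an aryl Grignard with catalytic copper leaving the alkenyl C–I bond alone at this temperature.

**Step 6**
Reactants: 13 4-[(E)-4-iodopent-3-en-1-yl]-2-(2-methylpent-4-en-2-yl)furan
Product: 15 [8](2,4)furanophane (C11 and C9 of the furan joined by C1–C8; C1 gem-dimethyl; C5 methyl; E C5=C6; achiral), via B-alkyl-9-BBN borane 14 (not isolated)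
Conditions: 9-BBN (1.3 equiv), THF, rt; then slow addition to Pd(dppf)Cl2 (15 mol%), AsPh3, Cs2CO3, DMF/THF/H2O, 45 °C, 2 mM
Reagents that add atoms: none
Why: 9-BBN should add only to the monosubstituted olefin and place boron on C4, and intramolecular B-alkyl Suzuki–Miyaura coupling with the alkenyl iodide under high dilution forms C4–C5 with retention of the E geometry and closes the 11-membered carbocycle.

**Step 7**
Reactants: 15 [8](2,4)furanophane
Product: 17 bridged γ-hydroxybutenolide (C12 lactone carbonyl; C11 hemiketal; racemic), via endoperoxide 16 (not isolated)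
Conditions: O2, visible light, TPP (1 mol%), i-Pr2NEt (3 equiv), CH2Cl2, −78 °C → rt
Reagents that add atoms: dioxygen, O=O
Why: Singlet oxygen should add suprafacially in a [4+2] cycloaddition across the furan α-carbons C11 and C12 to give the 2,3,7-trioxabicyclo[2.2.1]heptene 16, after which the hindered amine removes the only hydrogen on a peroxide-bearing carbon (C12–H) and the O–O bond breaks (Kornblum–DeLaMare-type collapse), leaving the lactone C=O at C12 and the hemiketal at C11. The closest known reaction is the base-mediated photooxygenation of 3-alkyl- and 2,4-dialkylfurans to γ-hydroxybutenolides. No carbocycle is closed: the peroxide bridge of the cycloadduct is transient and the five-membered oxygen ring of the furan persists as the butenolide ring. The one new stereocentre, hemiketal C11, is uncontrolled (racemate) and is erased in step 8. The step needs chemoselectivity for the furan over the C5=C6 olefin, which rests on furan cycloaddition being much faster than the ene reaction of a trisubstituted olefin at −78 °C with irradiation stopped at full conversion, and regioselective collapse, which is secured because C11 is fully substituted and only C12 carries a hydrogen.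

**Step 8**
Reactants: 17 bridged γ-hydroxybutenolide
Product: 19 allyl (5E,9Z)-1,1,5-trimethyl-11-oxocycloundeca-5,9-diene-9-carboxylate (route numbering), via cesium keto carboxylate 18 (not isolated)
Conditions: Cs2CO3 (1.2 equiv), allyl bromide (1.5 equiv), DMF, 0 °C → rt
Reagents that add atoms: allyl bromide, C=CCBr
Why: Base should open the hemiketal to the keto carboxylate, whose SN2 O-alkylation is favoured over alkylation of the hindered tertiary hemiketal oxygen, giving the open ester with the C9=C10 geometry inherited from the lactone.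

**Step 9**
Reactants: 19 allyl (5E,9Z)-keto ester
Product: 20 allyl (5E,9E)-1,1,5-trimethyl-11-oxocycloundeca-5,9-diene-9-carboxylate (C8 and C11 cis on C9=C10)
Conditions: I2 (5 mol%), CH2Cl2, visible light, rt
Reagents that add atoms: none
Why: Reversible iodine-atom addition at C10 of the γ-oxo enoate (iodine-catalysed Z→E isomerization of an ene-keto-ester) should let C9=C10 relax to the less strained ring-cis isomer with ester and ketone trans, whereas the unactivated C5=C6 olefin should not isomerize at room temperature and is not exposed to electrophilic thiyl radicals, which add reversibly to such olefins.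

**Step 10**
Reactants: 20 allyl (5E,9E)-keto ester
Product: 21 allyl (5E,9E,11R)-11-hydroxy-1,1,5-trimethylcycloundeca-5,9-diene-9-carboxylate
Conditions: (S)-Me-CBS (20 mol%), catecholborane (1.5 equiv), toluene, −78 → −40 °C; then MeOH
Reagents that add atoms: none
Why: In this CBS reduction the ketone should bind the oxazaborolidine anti to the tert-alkyl C1 flank (large group, the twisted alkenyl flank acting as the small one), so that the (S)-catalyst delivers hydride to the face giving 11R, while catecholborane at low temperature spares both olefins and the ester.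

**Step 11**
Reactants: 21 allyl (5E,9E,11R)-hydroxy ester
Product: 22 allyl (5E,9E,11R)-11-(benzoyloxy)-1,1,5-trimethylcycloundeca-5,9-diene-9-carboxylate
Conditions: BzCl (2 equiv), Et3N, DMAP (0.3 equiv), CH2Cl2, 0 °C → rt
Reagents that add atoms: benzoyl chloride, O=C(Cl)c1ccccc1
Why: DMAP-catalysed acyl transfer should benzoylate the hindered secondary alcohol at oxygen with no change at C11.

**Step 12**
Reactants: 22 allyl (5E,9E,11R)-benzoate
Product: 23 allyl (5R,6R,9E,11R)-11-(benzoyloxy)-5,6-epoxy-1,1,5-trimethylcycloundec-9-ene-9-carboxylate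
Conditions: D-fructose-derived Shi ketone (30 mol%), Oxone, K2CO3, Bu4NHSO4, MeCN/DMM/aq. borate–EDTA buffer (pH ≈ 10.5), 0 °C
Reagents that add atoms: potassium peroxymonosulfate (Oxone), [K+].[O-]S(=O)(=O)OO
Why: In this Shi epoxidation the chiral dioxirane should attack only the electron-rich E-trisubstituted C5=C6 olefin, syn oxygen transfer keeping C4 and C7 trans and the spiro transition state of the D-fructose-derived ketone setting 5R,6R under reagent control, the sense this catalyst shows with E-trisubstituted olefins.

**Step 13**
Reactants: 23 allyl (5R,6R,9E,11R)-epoxy benzoate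
Product: 24 (5R,6R,9E,11R)-11-(benzoyloxy)-5,6-epoxy-1,1,5-trimethylcycloundec-9-ene-9-carboxylic acid (CNP0377917.1)
Conditions: Pd(PPh3)4 (5 mol%), morpholine (3 equiv), THF, 0 °C → rt; pH 5 buffer work-up
Reagents that add atoms: none
Why: Tsuji–Trost deallylation, in which Pd(0) ionizes the unhindered allyl ester far faster than the hindered C11 benzoate and morpholine captures the π-allyl fragment, should release the acid under neutral conditions that spare the epoxide.

**Compound list**
1 | methyl 4-bromofuran-2-carboxylate | COC(=O)c1cc(Br)co1 | starting material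
2 | methylmagnesium bromide | C[Mg]Br | starting material
3 | 1-(4-bromofuran-2-yl)ethan-1-one (not isolated) | CC(=O)c1cc(Br)co1 | intermediate
4 | 2-(4-bromofuran-2-yl)propan-2-ol | CC(C)(O)c1cc(Br)co1 | intermediate
5 | allyltrimethylsilane | C=CC[Si](C)(C)C | starting material
6 | 4-bromo-2-(2-methylpent-4-en-2-yl)furan | C=CCC(C)(C)c1cc(Br)co1 | intermediate
7 | pent-3-yn-1-ol | CC#CCCO | starting material
8 | (E)-alkenylzirconocene chloride of the zirconium alkoxide of 7, Zr on the methyl-bearing carbon (not isolated) | C/C([Zr](Cl)(C1C=CC=C1)C1C=CC=C1)=C\CCO[Zr](Cl)(C1C=CC=C1)C1C=CC=C1 | intermediate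
9 | (E)-4-iodopent-3-en-1-ol | C/C(I)=C\CCO | intermediate
10 | (E)-4-iodopent-3-en-1-yl trifluoromethanesulfonate | C/C(I)=C\CCOS(=O)(=O)C(F)(F)F | intermediate
11 | [5-(2-methylpent-4-en-2-yl)furan-3-yl]lithium (not isolated) | C=CCC(C)(C)c1cc([Li])co1 | intermediate
12 | [5-(2-methylpent-4-en-2-yl)furan-3-yl]magnesium bromide (not isolated) | C=CCC(C)(C)c1cc([Mg]Br)co1 | intermediate
13 | 4-[(E)-4-iodopent-3-en-1-yl]-2-(2-methylpent-4-en-2-yl)furan | C=CCC(C)(C)c1cc(CC/C=C(\C)I)co1 | intermediate
14 | 9-{4-[4-((E)-4-iodopent-3-en-1-yl)furan-2-yl]-4-methylpentyl}-9-borabicyclo[3.3.1]nonane (not isolated) | C/C(I)=C\CCc1coc(C(C)(C)CCCB2C3CCCC2CCC3)c1 | intermediate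
15 | [8](2,4)furanophane: furan C-2 (C11) and C-4 (C9) joined by C1(Me)2–C2H2–C3H2–C4H2–C5(Me)=C6H–C7H2–C8H2, E at C5=C6, achiral | CC1(C)CCC/C(C)=C/CCc2coc1c2 | intermediate
16 | furan endoperoxide, peroxide bridge between C11 and C12, racemic (not isolated) | CC1(C)CCC/C(C)=C/CCC2=CC13OOC2O3 | intermediate
17 | bridged γ-hydroxybutenolide, lactone C12(=O)–O–C11(OH), C9=C10 in the lactone ring, E C5=C6, racemic at C11 | CC1(C)CCC/C(C)=C/CCC2=CC1(O)OC2=O | intermediate
18 | cesium (5E,9Z)-1,1,5-trimethyl-11-oxocycloundeca-5,9-diene-9-carboxylate (not isolated) | CC1(C)CCC/C(C)=C/CC/C(C(=O)[O-])=C/C1=O.[Cs+] | intermediate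
19 | allyl (5E,9Z)-1,1,5-trimethyl-11-oxocycloundeca-5,9-diene-9-carboxylate | CC1(C)CCC/C(C)=C/CC/C(C(=O)OCC=C)=C/C1=O | intermediate
20 | allyl (5E,9E)-1,1,5-trimethyl-11-oxocycloundeca-5,9-diene-9-carboxylate | CC1(C)CCC/C(C)=C/CC/C(C(=O)OCC=C)=C\C1=O | intermediate
21 | allyl (5E,9E,11R)-11-hydroxy-1,1,5-trimethylcycloundeca-5,9-diene-9-carboxylate | CC1(C)CCC/C(C)=C/CC/C(C(=O)OCC=C)=C\[C@H]1O | intermediate
22 | allyl (5E,9E,11R)-11-(benzoyloxy)-1,1,5-trimethylcycloundeca-5,9-diene-9-carboxylate | CC1(C)CCC/C(C)=C/CC/C(C(=O)OCC=C)=C\[C@H]1OC(=O)c1ccccc1 | intermediate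
23 | allyl (5R,6R,9E,11R)-11-(benzoyloxy)-5,6-epoxy-1,1,5-trimethylcycloundec-9-ene-9-carboxylate | CC1(C)CCC[C@@]2(C)O[C@@H]2CC/C(C(=O)OCC=C)=C\[C@H]1OC(=O)c1ccccc1 | intermediate
24 | (5R,6R,9E,11R)-11-(benzoyloxy)-5,6-epoxy-1,1,5-trimethylcycloundec-9-ene-9-carboxylic acid | CC1(C)CCC[C@@]2(C)O[C@@H]2CC/C(C(=O)O)=C\[C@H]1OC(=O)c1ccccc1 | target

**Step count.** Total: 13 steps. Longest linear sequence: 11 steps (1 → 4 → 6 → 13 → 15 → 17 → 19 → 20 → 21 → 22 → 23 → 24; the branch from 7 through 9 and 10 is equally long).

**Steps most likely to fail**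

Step 7. Singlet oxygen may also attack the C5=C6 olefin in an ene reaction, or the strained endoperoxide may break down before the amine-induced collapse. The fallback sets out from 15 and avoids singlet oxygen. Oxidative furan opening with NBS (1.05 equiv, NaHCO3, THF/H2O, −20 °C) should give the (5E,9Z)-11-oxo-9-formyl macrocycle, keto aldehyde F1. Pinnick oxidation of the crude aldehyde (NaClO2, NaH2PO4, 2-methyl-2-butene, t-BuOH/H2O) then gives the keto acid, which closes to the hydroxybutenolide, and the route is rejoined at 17.

Step 6. Intermolecular coupling to oligomers, or protodeboronation and β-hydride loss of the alkylpalladium species, may outrun closure of the strained ring. The fallback closes the ring at C8–C9 instead; it sets out from 6 and 9 and bypasses steps 4 and 5.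
- Hydroboration of 6 with 9-BBN gives the B-alkyl borane F2.
- Intermolecular B-alkyl Suzuki coupling of F2 with alkenyl iodide 9 (Pd(dppf)Cl2, Cs2CO3, DMF/THF/H2O, rt), at which the furyl bromide should stay inert, gives (E)-8-(4-bromofuran-2-yl)-4,8-dimethylnon-3-en-1-ol F3.
- Appel iodination (I2, PPh3, imidazole) gives the primary iodide F4.
- Zinc insertion (Zn, LiCl, THF) gives the alkylzinc iodide F5.
- Slow addition of F5 to Pd(OAc)2/SPhos in THF at high dilution closes the ring by intramolecular Negishi coupling, and the route is rejoined at 15.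

Step 10. Facial selectivity may be poor if the catalyst does not distinguish the tert-alkyl flank from the alkenyl flank of the macrocyclic ketone. The fallback sets out from 20 and replaces asymmetric induction by resolution. Luche reduction (NaBH4, CeCl3·7H2O, MeOH, −78 → 0 °C) gives 21 together with its enantiomer, the (11S)-alcohol F6. The two are separated by preparative chromatography on a chiral stationary phase, and the route is rejoined at 21. F6 is returned to 20 by Dess–Martin oxidation and recycled.

**Further compounds**
F1 | step 7 | (5E,9Z)-1,1,5-trimethyl-11-oxocycloundeca-5,9-diene-9-carbaldehyde | CC1(C)CCC/C(C)=C/CC/C(C=O)=C/C1=O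
F2 | step 6 | 9-[4-(4-bromofuran-2-yl)-4-methylpentyl]-9-borabicyclo[3.3.1]nonane | CC(C)(CCCB1C2CCCC1CCC2)c1cc(Br)co1
F3 | step 6 | (E)-8-(4-bromofuran-2-yl)-4,8-dimethylnon-3-en-1-ol | OCC/C=C(\C)CCCC(C)(C)c1cc(Br)co1
F4 | step 6 | 4-bromo-2-[(E)-9-iodo-2,6-dimethylnon-6-en-2-yl]furan | ICC/C=C(\C)CCCC(C)(C)c1cc(Br)co1
F5 | step 6 | [(E)-8-(4-bromofuran-2-yl)-4,8-dimethylnon-3-en-1-yl]zinc iodide | I[Zn]CC/C=C(\C)CCCC(C)(C)c1cc(Br)co1
F6 | step 10 | allyl (5E,9E,11S)-11-hydroxy-1,1,5-trimethylcycloundeca-5,9-diene-9-carboxylate | CC1(C)CCC/C(C)=C/CC/C(C(=O)OCC=C)=C\[C@@H]1O
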